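**Plan**
Retrosynthesis: ring C is opened at C13=C15 (ring-closing metathesis) and at C11–C12 and C14–C16 (allylborations of a C11/C14 dialdehyde); ring B is then cut at C8–C9 and C5–C6 together; C9–C10 goes back to an asymmetric Tsuji allylation of 2,6,6-trimethylcyclohex-2-en-1-one (ring A).
Enabling feature: in ring B, C8 (tertiary OH) lies between the C7 and C14 carbonyl-level carbons and β to the C11 carbonyl, so C7–C8–C14 is a vicinal tricarbonyl array; its central carbon C8 takes the C9 enolate and its acetyl arm C6 closes on the C5 ketone carbon of ring A.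
Forward: ring A (quaternary C10 set first) → ring B by a one-pot titanium aldol/Mukaiyama aldol annulation → oxygenation of C3, C7, C1, C2 → ring C by double allylboration and metathesis → oxidation to the base-sensitive skipped enedione last.
Stereochemistry: C10 from the chiral palladium catalyst; C8 and C9 in the key step; C5 by hydrogen-atom-transfer reduction of the C5=C6 enone (trans-decalin); C3, C1 and C2 by reagent approach anti to the C10 methyl; C7 by hydride delivery from the C8 hydroxyl.

Key step: step 9

Remark: isopimarane-type locants are used (ring A C1–C5/C10, ring B C5–C10, ring C C8, C9, C11–C16 with C14 on C8 and the olefinic methyl on C13); β is the face of the C10 methyl, α the opposite face; the transient carbinol centres C11 and C14 of 27–29, the side-chain carbinol of 5 and the orthoester carbon of 21 are formed without control and are drawn without configuration.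

Step 1
Reactants: 1 2,6,6-trimethylcyclohex-2-en-1-one; 2 allyl chloroformate
Product: 3 allyl 2,6,6-trimethylcyclohexa-1,3-dien-1-yl carbonate
Conditions: LiN(i-Pr)2, TMEDA, THF, −78 °C; then 2, −78 → 0 °C
Reagents that add atoms: none
Why: Because C6 of the enone is quaternary, the base can only remove a γ-hydrogen to form the linear dienolate, whose O-acylation by the chloroformate (enol carbonate formation) gives the substrate for the Tsuji allylation.

Step 2
Reactants: 3 allyl 2,6,6-trimethylcyclohexa-1,3-dien-1-yl carbonate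
Product: 4 (R)-2-allyl-2,6,6-trimethylcyclohex-3-en-1-one
Conditions: Pd2(dba)3 (2.5 mol%), (S)-t-Bu-PHOX (6 mol%), THF, 25 °C
Reagents that add atoms: none
Why: Enantioselective decarboxylative allylic alkylation (Tsuji allylation): zerovalent palladium ionises the allyl carbonate, CO2 is lost and the PHOX-bound allylpalladium dienolate couples at the α-carbon, which should create the quaternary centre (later C10) as the (R) isomer by analogy with 2-methylcyclohexanone enolates (the antipodal ligand would be used if the sense proved opposite).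

Step 3
Reactants: 4 (R)-2-allyl-2,6,6-trimethylcyclohex-3-en-1-one
Product: 6 2-[(1R)-1,3,3-trimethyl-2-oxocyclohex-5-en-1-yl]acetaldehyde, via terminal diol 5 (not isolated)
Conditions: K2OsO2(OH)4 (1 mol%), (DHQD)2PHAL (2 mol%), NMO, t-BuOH/H2O, 0 °C; then NaIO4, rt
Reagents that add atoms: 4-methylmorpholine N-oxide C[N+]1([O-])CCOCC1; water O
Why: Ligand-accelerated dihydroxylation followed by periodate glycol cleavage (Lemieux–Johnson type) should shorten only the side chain, because the phthalazine-ligated osmium reacts much faster with the monosubstituted allyl olefin than with the cis-disubstituted ring olefin next to the quaternary carbon.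

Step 4
Reactants: 6 2-[(1R)-1,3,3-trimethyl-2-oxocyclohex-5-en-1-yl]acetaldehyde
Product: 7 2-[(1R)-1,3,3-trimethyl-2-oxocyclohex-5-en-1-yl]acetic acid
Conditions: NaClO2, NaH2PO4, 2-methylbut-2-ene, t-BuOH/H2O, 0 °C → rt
Reagents that add atoms: sodium chlorite [Na+].[O-]Cl=O
Why: Pinnick oxidation converts the aldehyde to the acid while the olefin scavenger protects the ring double bond from hypochlorite.

Step 5
Reactants: 7 2-[(1R)-1,3,3-trimethyl-2-oxocyclohex-5-en-1-yl]acetic acid
Product: 8 S-ethyl 2-[(1R)-1,3,3-trimethyl-2-oxocyclohex-5-en-1-yl]ethanethioate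
Conditions: EtSH, DCC, DMAP (cat.), CH2Cl2, 0 °C → rt
Reagents that add atoms: ethanethiol CCS
Why: Steglich-type carbodiimide coupling gives the S-ethyl thioester, chosen because it enolises under soft TiCl4/amine conditions and can later be reduced to the aldehyde beside O-esters.

Step 6
Reactants: 9 2,2,6-trimethyl-4H-1,3-dioxin-4-one
Product: 10 S-ethyl 3-oxobutanethioate
Conditions: EtSH, toluene, sealed tube, 110 °C
Reagents that add atoms: ethanethiol CCS
Why: Thermal retro-[4+2] fragmentation of the dioxinone releases acetylketene, which the thiol traps to give the β-keto thioester (acylketene acylation).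

Step 7
Reactants: 10 S-ethyl 3-oxobutanethioate
Product: 11 S-ethyl 2,3-dioxobutanethioate
Conditions: SeO2, 1,4-dioxane, 90 °C; then azeotropic drying (toluene)
Reagents that add atoms: selenium dioxide O=[Se]=O
Why: Riley oxidation of the doubly activated methylene should give the vicinal tricarbonyl compound whose central carbon becomes C8.

Step 8
Reactants: 11 S-ethyl 2,3-dioxobutanethioate
Product: 12 S-ethyl 3-[(tert-butyldimethylsilyl)oxy]-2-oxobut-3-enethioate
Conditions: TBSOTf, Et3N, CH2Cl2, −78 °C
Reagents that add atoms: tert-butyldimethylsilyl trifluoromethanesulfonate CC(C)(C)[Si](C)(C)OS(=O)(=O)C(F)(F)F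
Why: Only the acetyl group of 11 can enolise, so enol silylation should give a single silyl enol ether in which C6=C7 is a masked nucleophile and C8 is the only remaining ketone.

Step 9
Reactants: 8 S-ethyl 2-[(1R)-1,3,3-trimethyl-2-oxocyclohex-5-en-1-yl]ethanethioate; 12 S-ethyl 3-[(tert-butyldimethylsilyl)oxy]-2-oxobut-3-enethioate
Product: 15 ring A/B dienone dithioester (C1=C2; C5=C6–C7=O; 8β-OH; 8α- and 9β-C(=O)SEt; 9α-H), via aldol adduct 13 (not isolated), via bicyclic ketol 14 (not isolated)
Conditions: TiCl4 (2.5 equiv), n-Bu3N (1.2 equiv), CH2Cl2, −78 °C; then 12, −78 → −20 °C; then TFA, 0 °C → rt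
Reagents that add atoms: none
Why: Proposed new method: TiCl4/n-Bu3N soft-enolises the thioester of 8 (its only enolisable site, since the C5 ketone has no α-hydrogen) and the titanium enolate at C9 adds to the C8 ketone of 12, activated by chelation with the flanking thioester carbonyl (C8–C9 bond, adduct 13); this addition turns the electron-poor 2-silyloxy enone into an ordinary silyl enol ether, which then attacks the TiCl4-activated C5 ketone in an intramolecular Mukaiyama aldol (C5–C6 bond, ketol 14), and TFA dehydrates the β-ketol to enone 15. The closest known reaction types are the titanium-mediated crossed aldol of thioesters with α-keto esters and the Mukaiyama aldol, combined here as a Robinson-like (3+3) annulation. Ring B closes by a 6-(enolendo)-exo-trig aldol that can only give the cis-fused ketol, which is why C5 is returned to sp2 by dehydration and set later by reduction. C9 is epimerisable α to its thioester and should settle with that group equatorial (9α-H, trans to the C10 methyl), while C8 is set in the chelated chair transition state of the first aldol with the hydroxyl axial (β) and the C14 thioester equatorial, the arrangement also preferred thermodynamically beside the axial C10 methyl. The step needs 1,2-addition at C8 instead of conjugate addition at C6, which bidentate activation of the 1,2-dicarbonyl favours, and closure on C5 instead of Claisen attack on the C11 thioester, which is secured because a silyl enol ether does not acylate a thioester.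

Step 10
Reactants: 15 ring A/B dienone dithioester
Product: 16 3α-hydroxy dienone dithioester
Conditions: SeO2 (0.5 equiv), t-BuOOH, CH2Cl2, rt → 40 °C
Reagents that add atoms: tert-butyl hydroperoxide (oxygen relayed through SeO2) CC(C)(C)OO
Why: Selenium dioxide allylic oxidation (ene reaction then [2,3]-shift) can only use the C3 hydrogens, since C10 is quaternary and the C5=C6 enone has no allylic hydrogen, and selenium should approach C1 anti to the C10 methyl so that oxygen returns to C3 on the α face.

Step 11
Reactants: 16 3α-hydroxy dienone dithioester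
Product: 17 3α-benzoyloxy dienone dithioester
Conditions: BzCl, pyridine, DMAP (cat.), CH2Cl2, 0 °C → rt
Reagents that add atoms: benzoyl chloride O=C(Cl)c1ccccc1
Why: DMAP-catalysed acylation places the first benzoate on the only secondary hydroxyl, the tertiary C8 hydroxyl between two carbonyl groups being too hindered to react.

Step 12
Reactants: 17 3α-benzoyloxy dienone dithioester
Product: 18 trans-fused 7-ketone (5α-H; C1=C2 retained)
Conditions: Mn(dpm)3 (10 mol%), PhSiH3, i-PrOH, rt, argon
Reagents that add atoms: none
Why: Metal-hydride hydrogen-atom-transfer conjugate reduction saturates only the enone olefin (the 1,2-disubstituted C1=C2 bond is inert), and hydrogen should reach C5 from the α face, away from the axial C10 and C4 methyls, to give the trans-decalin.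

Step 13
Reactants: 18 trans-fused 7-ketone
Product: 19 7α,8β-diol (C1=C2; 3α-OBz)
Conditions: Me4NBH(OAc)3, MeCN/AcOH, −30 °C
Reagents that add atoms: none
Why: Hydroxyl-directed (Saksena–Evans) reduction: the C8 hydroxyl binds boron and delivers hydride to C7 from the β face, giving the 7α-alcohol trans to the 8β-hydroxyl while thioesters and benzoate stay untouched.

Step 14
Reactants: 19 7α,8β-diol
Product: 20 1α,2α,7α,8β-tetrol 3α-benzoate
Conditions: OsO4 (5 mol%), NMO, acetone/H2O, rt
Reagents that add atoms: 4-methylmorpholine N-oxide C[N+]1([O-])CCOCC1; water O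
Why: Upjohn dihydroxylation of C1=C2 should occur on the α face because the β face is shielded by the axial C10 methyl on the allylic carbon, giving the all-cis 1α,2α-diol beside the 3α-benzoate.

Step 15
Reactants: 20 1α,2α,7α,8β-tetrol 3α-benzoate
Product: 22 1α,3α-dibenzoate 2α,7α,8β-triol, via cyclic orthobenzoate 21 (not isolated)
Conditions: PhC(OMe)3, CSA (cat.), CH2Cl2, rt; then 80% aq. AcOH, rt
Reagents that add atoms: trimethyl orthobenzoate COC(OC)(OC)c1ccccc1; water O
Why: The cis-1,2-diol forms a five-membered cyclic orthoester whose acid hydrolysis opens to the axial ester (orthoester acyl transfer), so the benzoate ends on the axial C1 oxygen and the equatorial C2 hydroxyl is freed.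

Step 16
Reactants: 22 1α,3α-dibenzoate 2α,7α,8β-triol
Product: 23 2α,7α-diacetate 1α,3α-dibenzoate dithioester
Conditions: Ac2O, DMAP, Et3N, CH2Cl2, rt
Reagents that add atoms: acetic anhydride CC(=O)OC(C)=O
Why: DMAP-catalysed acetylation esterifies the two remaining secondary hydroxyls (C2 and C7) in one step, the tertiary C8 hydroxyl being too hindered.

Step 17
Reactants: 23 2α,7α-diacetate 1α,3α-dibenzoate dithioester
Product: 24 C11/C14 dialdehyde
Conditions: Et3SiH, Pd on carbon (10%), acetone, rt
Reagents that add atoms: none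
Why: Fukuyama reduction (oxidative addition of the C–S bond to palladium, then hydride transfer from the silane) converts both thioesters to aldehydes without touching acetates, benzoates or the tertiary alcohol.

Step 18
Reactants: 24 C11/C14 dialdehyde; 25 2-methylallylboronic acid pinacol ester; 26 allylboronic acid pinacol ester
Product: 28 diene diol (C11 methallyl carbinol; C14 allyl carbinol), via methallyl carbinol aldehyde 27 (not isolated)
Conditions: 25 (1.05 equiv), toluene, −78 → 0 °C; then 26 (3 equiv), 40 °C; triethanolamine work-up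
Reagents that add atoms: none
Why: Allylboration through a closed six-membered transition state: the methallyl boronate should be consumed first by the less hindered C11 aldehyde and the allyl boronate then adds to the neopentylic C14 aldehyde, installing both olefin arms without base.

Step 19
Reactants: 28 diene diol
Product: 29 ring C cyclooctene 11,14-diol
Conditions: second-generation Grubbs catalyst (10 mol%), toluene (2 mM), 80 °C
Reagents that add atoms: none
Why: Ring-closing metathesis of the allyl and methallyl arms, held gauche as trans-diequatorial substituents at C8/C9, closes the eight-membered ring, whose trisubstituted olefin can only be Z.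

Step 20
Reactants: 29 ring C cyclooctene 11,14-diol
Product: 30 CNP0214674.2 (target)
Conditions: IBX, DMSO, rt
Reagents that add atoms: none
Why: IBX oxidation converts both secondary carbinols to the C11 and C14 ketones under neutral conditions without cleaving the C8/C14 glycol, so the skipped enedione appears only in the last step.

**Compound list**
1 | 2,6,6-trimethylcyclohex-2-en-1-one | CC1=CCCC(C)(C)C1=O | starting material
2 | allyl chloroformate | C=CCOC(Cl)=O | starting material
3 | allyl 2,6,6-trimethylcyclohexa-1,3-dien-1-yl carbonate | C=CCOC(=O)OC1=C(C)C=CCC1(C)C | intermediate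
4 | (R)-2-allyl-2,6,6-trimethylcyclohex-3-en-1-one | C1=C[C@](CC=C)(C)C(=O)C(C)(C)C1 | intermediate
5 | (2R)-2-(2,3-dihydroxypropyl)-2,6,6-trimethylcyclohex-3-en-1-one (side-chain carbinol not defined) | C1=C[C@](CC(O)CO)(C)C(=O)C(C)(C)C1 | intermediate
6 | 2-[(1R)-1,3,3-trimethyl-2-oxocyclohex-5-en-1-yl]acetaldehyde | C1=C[C@](CC=O)(C)C(=O)C(C)(C)C1 | intermediate
7 | 2-[(1R)-1,3,3-trimethyl-2-oxocyclohex-5-en-1-yl]acetic acid | C1=C[C@](CC(O)=O)(C)C(=O)C(C)(C)C1 | intermediate
8 | S-ethyl 2-[(1R)-1,3,3-trimethyl-2-oxocyclohex-5-en-1-yl]ethanethioate | C1=C[C@](CC(=O)SCC)(C)C(=O)C(C)(C)C1 | intermediate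
9 | 2,2,6-trimethyl-4H-1,3-dioxin-4-one | CC1=CC(=O)OC(C)(C)O1 | starting material
10 | S-ethyl 3-oxobutanethioate | CCSC(=O)CC(C)=O | intermediate
11 | S-ethyl 2,3-dioxobutanethioate | CCSC(=O)C(=O)C(C)=O | intermediate
12 | S-ethyl 3-[(tert-butyldimethylsilyl)oxy]-2-oxobut-3-enethioate | CCSC(=O)C(=O)C(=C)O[Si](C)(C)C(C)(C)C | intermediate
13 | acyclic aldol adduct: S,S-diethyl 2-{1-[(tert-butyldimethylsilyl)oxy]ethenyl}-2-hydroxy-3-[(1S)-1,3,3-trimethyl-2-oxocyclohex-5-en-1-yl]butanebis(thioate), C8/C9 configured as in 15 | C1=C[C@]([C@H](C(=O)SCC)[C@@](O)(C(=O)SCC)C(=C)O[Si](C)(C)C(C)(C)C)(C)C(=O)C(C)(C)C1 | intermediate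
14 | cis-fused bicyclic ketol: 5β,8β-dihydroxy-7-oxo, C1=C2, 8α- and 9β-C(=O)SEt, 9α-H, 4,4,10β-trimethyl | C1=C[C@]2(C)[C@@](O)(CC(=O)[C@](O)(C(=O)SCC)[C@H]2C(=O)SCC)C(C)(C)C1 | intermediate
15 | ring A/B dienone dithioester: C1=C2, C5=C6–C7=O, 8β-OH, 8α- and 9β-C(=O)SEt, 9α-H, 4,4,10β-trimethyl | C1=C[C@]2(C)C(=CC(=O)[C@](O)(C(=O)SCC)[C@H]2C(=O)SCC)C(C)(C)C1 | intermediate
16 | 3α-hydroxy derivative of 15 | C1=C[C@]2(C)C(=CC(=O)[C@](O)(C(=O)SCC)[C@H]2C(=O)SCC)C(C)(C)[C@H]1O | intermediate
17 | 3α-benzoate of 16 | C1=C[C@]2(C)C(=CC(=O)[C@](O)(C(=O)SCC)[C@H]2C(=O)SCC)C(C)(C)[C@H]1OC(=O)c1ccccc1 | intermediate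
18 | trans-fused 7-ketone: 5α-H, C1=C2, 3α-OBz, 8β-OH, 8α- and 9β-C(=O)SEt | C1=C[C@]2(C)[C@H](CC(=O)[C@](O)(C(=O)SCC)[C@H]2C(=O)SCC)C(C)(C)[C@H]1OC(=O)c1ccccc1 | intermediate
19 | 7α,8β-diol of 18 | C1=C[C@]2(C)[C@H](C[C@H](O)[C@](O)(C(=O)SCC)[C@H]2C(=O)SCC)C(C)(C)[C@H]1OC(=O)c1ccccc1 | intermediate
20 | 1α,2α,7α,8β-tetrol 3α-benzoate dithioester | O[C@H]1[C@@H](O)[C@]2(C)[C@H](C[C@H](O)[C@](O)(C(=O)SCC)[C@H]2C(=O)SCC)C(C)(C)[C@H]1OC(=O)c1ccccc1 | intermediate
21 | 1α,2α-O-(α-methoxybenzylidene) cyclic orthobenzoate of 20 (orthoester carbon not defined) | COC1(c2ccccc2)O[C@H]2[C@@H](O1)[C@]3(C)[C@H](C[C@H](O)[C@](O)(C(=O)SCC)[C@H]3C(=O)SCC)C(C)(C)[C@H]2OC(=O)c1ccccc1 | intermediate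
22 | 1α,3α-dibenzoate 2α,7α,8β-triol dithioester | O[C@H]1[C@@H](OC(=O)c2ccccc2)[C@]2(C)[C@H](C[C@H](O)[C@](O)(C(=O)SCC)[C@H]2C(=O)SCC)C(C)(C)[C@H]1OC(=O)c1ccccc1 | intermediate
23 | 2α,7α-diacetate 1α,3α-dibenzoate 8β-ol dithioester | CC(=O)O[C@H]1[C@@H](OC(=O)c2ccccc2)[C@]2(C)[C@H](C[C@H](OC(C)=O)[C@](O)(C(=O)SCC)[C@H]2C(=O)SCC)C(C)(C)[C@H]1OC(=O)c1ccccc1 | intermediate
24 | C11/C14 dialdehyde (8α- and 9β-formyl) | CC(=O)O[C@H]1[C@@H](OC(=O)c2ccccc2)[C@]2(C)[C@H](C[C@H](OC(C)=O)[C@](O)(C=O)[C@H]2C=O)C(C)(C)[C@H]1OC(=O)c1ccccc1 | intermediate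
25 | 2-methylallylboronic acid pinacol ester | CC(=C)CB1OC(C)(C)C(C)(C)O1 | starting material
26 | allylboronic acid pinacol ester | C=CCB1OC(C)(C)C(C)(C)O1 | starting material
27 | C11 methallyl carbinol, C14 aldehyde (C11 carbinol not defined) | CC(=O)O[C@H]1[C@@H](OC(=O)c2ccccc2)[C@]2(C)[C@H](C[C@H](OC(C)=O)[C@](O)(C=O)[C@H]2C(O)CC(C)=C)C(C)(C)[C@H]1OC(=O)c1ccccc1 | intermediate
28 | diene diol: C11 methallyl carbinol, C14 allyl carbinol (carbinols not defined) | CC(=O)O[C@H]1[C@@H](OC(=O)c2ccccc2)[C@]2(C)[C@H](C[C@H](OC(C)=O)[C@](O)(C(O)CC=C)[C@H]2C(O)CC(C)=C)C(C)(C)[C@H]1OC(=O)c1ccccc1 | intermediate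
29 | ring C (Z)-cyclooctene 11,14-diol (carbinols not defined) | CC(=O)O[C@H]1[C@@H](OC(=O)c2ccccc2)[C@]2(C)[C@H](C[C@H](OC(C)=O)[C@]3(O)C(O)C/C=C(/C)CC(O)[C@H]32)C(C)(C)[C@H]1OC(=O)c1ccccc1 | intermediate
30 | CNP0214674.2: 1α,3α-dibenzoyloxy-2α,7α-diacetoxy-8β-hydroxy-11,14-dioxo 6/6/8 tricycle, 5α-H, 9α-H, 10β-Me, (Z)-C13=C15 | CC(=O)O[C@H]1[C@@H](OC(=O)c2ccccc2)[C@]2(C)[C@H](C[C@H](OC(C)=O)[C@]3(O)C(=O)C/C=C(/C)CC(=O)[C@H]32)C(C)(C)[C@H]1OC(=O)c1ccccc1 | target

Total steps: 20. Longest linear sequence: 17 steps (steps 1–5 and 9–20).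

**Steps most likely to fail**
First, step 9 (the new method). The second aldol may stall at the doubly neopentyl C5 ketone, conjugate addition or a hetero-Diels–Alder reaction at C6 of 12 may compete with 1,2-addition, or facial control at C8 may be poor. The fallback uses known steps and sets out from 8 and 12: the titanium aldol is stopped at −78 °C and adduct 13 is isolated; NBS converts its silyl enol ether into α-bromo ketone F1; SmI2 (THF, −78 °C) then forms the samarium enolate, which closes ring B by a Reformatsky-type aldol on the C5 ketone to give ketol 14; TsOH dehydration rejoins the route at 15.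

Second, step 10. The ene step may be slow at the hindered C1 terminus, may over-oxidise to the enone, or may deliver oxygen to the wrong face. The fallback sets out from 15: a Kharasch–Sosnovsky allylic acyloxylation (CuBr with a chiral bis(oxazoline) ligand, tert-butyl perbenzoate) abstracts a C3 hydrogen and places the benzoate at the less hindered C3 end of the allyl radical, with the ligand and the C10 methyl steering it to the α face. It rejoins the route directly at 17 and makes no new compound (F0).

Third, step 18. Discrimination between the two aldehydes may be poor, because the α-hydroxy aldehyde at C14 can react through boron–oxygen exchange, and the β-hydroxy dialdehyde 24 may dehydrate. The fallback sets out from 23: a Fukuyama reduction run to partial conversion reduces only the less hindered C11 thioester to give aldehyde thioester F2; methallylboration with 25 gives carbinol thioester F3; a second, forcing Fukuyama reduction then gives 27, where the route is rejoined before the allylboration with 26.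

**Further compounds**
F1 | step 9 | α-bromo ketone from 13 (C6–Br; C8/C9 as in 13) | C1=C[C@]([C@H](C(=O)SCC)[C@@](O)(C(=O)SCC)C(=O)CBr)(C)C(=O)C(C)(C)C1
F0 | step 10 | none | none
F2 | step 18 | C11 aldehyde, C14 S-ethyl thioester | CC(=O)O[C@H]1[C@@H](OC(=O)c2ccccc2)[C@]2(C)[C@H](C[C@H](OC(C)=O)[C@](O)(C(=O)SCC)[C@H]2C=O)C(C)(C)[C@H]1OC(=O)c1ccccc1
F3 | step 18 | C11 methallyl carbinol, C14 S-ethyl thioester (carbinol not defined) | CC(=O)O[C@H]1[C@@H](OC(=O)c2ccccc2)[C@]2(C)[C@H](C[C@H](OC(C)=O)[C@](O)(C(=O)SCC)[C@H]2C(O)CC(C)=C)C(C)(C)[C@H]1OC(=O)c1ccccc1
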